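X comes off E, and E forms reversibly from G.Q.D, so with 0.25 mM of D against 0.050 M of G I counted X as turns of a cycle: the catalyst charge times the time, divided by the seconds one turn takes.

| setting | gamma | theta | epsilon | beta |
|---|---|---|---|---|
| G | 0.050 M | 0.050 M | 0.050 M | 0.050 M |
| Q | 0.0600 M | 0.0600 M | 0.0600 M | 0.0600 M |
| D | 0.25 mM | 0.25 mM | 0.25 mM | 0.25 mM |
| temperature | 20 °C | 50 °C | 35 °C |  |
| time | 80 s | 80 s | 80 s | 80 s |
| remark |  |  |  | at 20 °C until 15 s, from then on at 50 °C |

    Q + D ⇌ Q.D (K1 = 18 L mol⁻¹, k1 = 340 L mol⁻¹ s⁻¹, Ea1 = 39.0 kJ mol⁻¹, ΔH1 = −60.0 kJ mol⁻¹)
    G + Q.D → G.Q.D (k2 = 1600 L mol⁻¹ s⁻¹, Ea2 = 39.0 kJ mol⁻¹)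
    G.Q.D ⇌ E (K3 = 0.39, k3 = 2.1 s⁻¹, Ea3 = 60.0 kJ mol⁻¹, ΔH3 = −90.0 kJ mol⁻¹)
    E → D + X (k4 = 9.9 s⁻¹, Ea4 = 59.0 kJ mol⁻¹)
    (constants at 20 °C)

- which flask leads in amount of X, in percent of the G charged ("all alike" within 1.5 percentage points) (gamma / theta / epsilon / beta / all alike)
- how much X is there at the end, in percent of the G charged: gamma
- how much X is there at the end, in percent of the G charged: theta
- how much X is there at the end, in percent of the G charged: epsilon
- how much X is there at the end, in percent of the G charged: beta

- constants are those at 20 °C; use the activation energies and enthalpies for any other temperature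

I began with the stretch from G.Q.D onward. I wrote the seconds for one turn there as the inverse of the forward constant of G.Q.D into E, plus the inverse of the product of that step's equilibrium constant and the constant of E going on to D + X; the second term is my allowance for E falling back. This gave 0.735 s for gamma, 0.625 s for epsilon and 0.892 s for theta. Warming shrank the first term but swelled the second, since the equilibrium constant fell from 0.39 to 0.0127 in theta, a larger factor than the 9.5 gained by the exit of E, so the sum came out lower in epsilon than at either end.

Next I added the rest of the cycle at the charged concentrations: the life of E, the wait of Q.D for G, and the wait of D for Q, stretched by Q.D falling back before G meets it. X then came to 44.0 % in gamma, 57.0 % in epsilon and 42.4 % in theta.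

The weak link was the charged concentrations, since G and Q are consumed as X forms. So I put the first answer back in, taking half of each first X from [G] and [Q] to get their means over the run. The second round gave 0.930 s for gamma, 0.959 s for theta and 0.726 s for epsilon. This last figure, the cycle time of epsilon, meaning the seconds one catalyst molecule needs per X at the mean [G] and [Q] of the run, is the quantity I carried. In epsilon the added terms stayed shorter than the stretch from G.Q.D, so I took G.Q.D as the resting state. I committed to X of 43.0 % in gamma, 41.7 % in theta and 55.1 % in epsilon. For beta, 15 s at the cycle time of gamma and the rest at that of theta gave 41.9 %.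

The forecast gave 42.7 % for gamma, 41.4 % for theta, 54.8 % for epsilon and 41.6 % for beta, named epsilon as leader, and held that on warming the equilibrium “collapses toward G.Q.D”. My numbers stood slightly above it in gamma, theta, epsilon and beta.

The simulation gave 42.8 % for gamma, 41.6 % for theta, 54.7 % for epsilon and 41.8 % for beta, with epsilon leading, so the forecast held.

Read back, the X of epsilon means 0.731 s per turn, against the 0.726 s I reckoned. In theta, the allowance for E falling back stood at 87.9 % of my cycle time. The undoing of E into G.Q.D is one part of what held theta at 41.6 %, acting together with the early reading: with the undoing removed X stood at 97.5 %, and at ten times the time at 100 %.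

With 0.020 M of G and otherwise as epsilon, the cycle time of epsilon allows 27.6 mM of X in the time, more than that charge, so I expected G to run out; that flask gave 98.6 % of X, with 1.2 % of its G left.

The numbers of this flask were drawn at random within sensible limits; the run is a simulation.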